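In a closed, stirred vessel, you can count how many times each catalyst charged has made product. Here is what you have.

| flask | substrate | partner | free catalyst | remark | time |
|---|---|---|---|---|---|
| theta | 39 mM | 23.4 mM | 0.27 mM | run made earlier |  |
| beta | 39 mM | 23.4 mM | 0.42 mM | run made earlier |  |
| zeta | 39 mM | 47 mM | 0.19 mM | run made earlier |  |
| flask | 39 mM | 23.4 mM | 0.19 mM |  | 80 min |

| run | time / min | product / % | substrate / % |
|---|---|---|---|
| theta | 8.00 | 2.8 | 97.8 |
| theta | 25.0 | 8.6 | 91.2 |
| theta | 40.0 | 12.3 | 87.3 |
| theta | 60.0 | 19.3 | 82.2 |
| beta | 5.00 | 1.8 | 97.8 |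
| beta | 12.0 | 6.6 | 93.6 |
| beta | 30.0 | 13.1 | 85.3 |
| beta | 60.0 | 25.5 | 71.4 |
| zeta | 15.0 | 3.9 | 94.7 |
| zeta | 30.0 | 9.5 | 90.8 |
| zeta | 50.0 | 12.0 | 86.2 |
| zeta | 60.0 | 14.4 | 84.2 |

(readings scatter by 1 percentage point)

- the analysis behind the earlier runs scatters by 1 percentage point, standard deviation

* product present at 80 min, in percent of the substrate charged
* substrate present at 80 min, in percent of the substrate charged

Read the last row of each run, at 60.0 min: take product in mM, divide by the free catalyst charged, then divide by the time. Theta gives 0.465 min⁻¹ and beta gives 0.395 min⁻¹, so beta sits lower. Zeta, with twice the [partner] but also less free catalyst than theta, gives 0.493 min⁻¹; two settings differ there, so this reading does not separate them. The flask has the [partner] of theta and beta, so take their mean, 0.430 min⁻¹: this is the turnover frequency, product made per catalyst charged per minute. It is a reading and carries the scatter, and the flask holds less free catalyst than either run, so using it there is an extrapolation.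

At that frequency the flask counts 34.4 turnovers per catalyst charged over 80 min. On 0.19 mM of catalyst and 39 mM of substrate, my reckoning gives 16.7 % product and so 83.3 % substrate.

The forecast, holding that “the rate is about first order in catalyst”, says 16.8 % (14 % to 19.5 %) product and 82 % (79 % to 85 %) substrate. Its substrate stands lower than mine.

The flask gives 17.2 % product and 82.5 % substrate, both inside those ranges.

    substrate + free catalyst ⇌ catalyst intermediate A (K = 22.0 M⁻¹, k = 57.0 M⁻¹ min⁻¹)
    partner + catalyst intermediate A → catalyst intermediate B (k = 190 M⁻¹ min⁻¹)
    catalyst intermediate B → by-product + catalyst intermediate C (k = 3.10 min⁻¹)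
    catalyst intermediate C ⇌ catalyst intermediate D (K = 1.10, k = 3.10 min⁻¹)
    catalyst intermediate D → free catalyst + product (k = 3.80 min⁻¹)

Counted the same way, the flask ran at 0.441 min⁻¹. Its product moves 5 points, out of the forecast's range, at 0.131 mM or 0.253 mM of free catalyst. Now take the neighbouring flask, the same with 0.48 mM of free catalyst. The carried 0.430 min⁻¹ gives it 42.3 % product. It holds 37.4 %, less than that, which is 0.380 min⁻¹, with substrate at 62 % and partner at 37 % of their charges.

(The runs were computed for an exercise; scatter was added.)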